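## The problem

The target 13 is a flavone: a benzopyranone (rings A and C fused along C4a–C8a) that carries ring B at C2 through one aryl–heteroaryl bond. It has no stereocentre, so the whole difficulty is regiochemical: six oxygen substituents, four of them methyl ethers (C3, C7, C8, C2') and two free phenols (C5, C5'). Ring A is a 1,2,3,5-tetraoxygenated benzene in which the two oxygens ortho to the C4 carbonyl, O1 and the C5 hydroxyl, must be told apart. Ring B is a hydroquinone monomethyl ether with its free oxygen para to the methoxyl. The C3 methoxyl sits on the enol-ether carbon of the pyranone, which ordinary flavone closures leave unsubstituted. Three things will not survive rough treatment: the pyranone, which strong nucleophiles open by addition at C2; the methyl ethers flanking the carbonyl, which Lewis acids cleave; and the electron-rich rings A and B, which are easily halogenated or oxidised. The enabling feature is the sequence C7-OMe, C8-OMe, O1 on ring A. If O1 is drawn from a third methoxyl, ring A is simply 3,4,5-trimethoxyphenol, whose single hydroxyl becomes the C5 hydroxyl. C2 and C3 can then be an alkyne between the C4 carbonyl and ring B, and closing O1–C2 with an iodine electrophile places a halogen at C3, where the last methoxyl is needed.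

## Retrosynthesis

**13 from 11 (C3–OMe and two O–S bonds).** The C3 methoxyl is traced back to an iodide and the two phenols to aryl tosylates, giving the 3-iodoflavone bis-tosylate 11. Oxidising a preformed flavone or chalcone at C3 would require a free phenol ortho to the ketone, which brings back the O1/C5 ambiguity, whereas the iodide is exactly what the ring closure delivers. The forward reaction must exchange a vinylic iodide for methoxide on a base-sensitive pyranone. Methoxide is therefore used first to cleave both sulfonates, giving the bis-phenoxide of 12, whose electron-rich ring C resists attack at C2, and CuI then mediates the C–O coupling. The simplification is modest, but in 11 all six oxygens are already differentiated.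

**11 from 10 (O1–C2 and C3–I, ring C).** Cutting O1–C2 and the C3–I bond opens ring C to the alkynone 10, in which O1 is still a methyl ether. The classical cut through a free ortho phenol (chalcone or 1,3-diketone) cannot use a symmetric ring A. This cut can, because the three adjacent methoxyls of 10 come from one purchased phenol, and the sulfonate on the other ortho oxygen decides which oxygen closes. The forward reaction must close 6-endo, use the ring A methoxyl and not that of ring B, and leave both arenes uniodinated.

**10 from 4 and 7 (C3–C4 bond).** The carbonyl–alkyne bond is cut to the aldehyde 4 and the terminal alkyne 7. Forward, 7 is metalated to the alkynylmagnesium chloride 8, added to 4 to give the carbinol 9, and 9 is oxidised to 10. Acylating the alkyne with an acid chloride would cost two more operations on ring A, and a carbonylative coupling would need a hindered ring A halide that is not accessible from a symmetric precursor. The cut divides the molecule into two fragments of similar size, each two steps from a purchased compound.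

**4 from 1 via 2 (O–S bond, then the formyl C–C bond).** Detosylation leads to the salicylaldehyde 2, and removal of the formyl group leads to 3,4,5-trimethoxyphenol 1, with tosyl chloride 3 as the sulfonyl source. Because 1 is symmetric, ortho-formylation can give only one product. A sulfonate is chosen over an ether because a benzyl or alkoxymethyl ether oxygen could itself close ring C with loss of its alkyl group. The tosylate is non-nucleophilic, deactivates ring A toward iodination, and is removed by base at the end.

**7 from 5 via 6 (alkyne carbon, then O–S bond).** The alkyne is traced to the aldehyde 6 by one-carbon homologation, and 6 to 5-hydroxy-2-methoxybenzaldehyde 5 and 3. Ring B is bought with its oxygen pattern complete, and the same sulfonate serves as protecting and deactivating group, so a single basic operation unmasks both phenols.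

## Roads not taken

**Alternative 1:** The cut goes through C4: both C4a–C4 and C4–C3 are broken and C4 is returned to carbon monoxide. Forward, Pd(dba)2 (zerovalent palladium) with a diphosphine would join three components to the 1,3-diketone A1. The components are the aryl iodide A2, CO and the enolate of the methoxymethyl ketone A3. Acid would then remove the methoxymethyl group and cyclodehydrate, and the C5 methyl ether and the benzyl ether would be cleaved last.
- Merits: three-component convergence; the C3 methoxyl arrives with A3, so no halogen exchange at C3 is needed; closure of a 1,3-diketone to a flavone is among the most dependable reactions of the field.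
- Weak points: the iodine of A2 lies between two ortho oxygen substituents on a tetra-oxygenated ring, so oxidative addition and acyl transfer are slow and reduction competes. A2 also needs a regiodefined tetraoxygenated arene and an iodination that must choose between two activated positions. A1 is a 2-alkoxy-1,3-diketone prone to retro-Claisen cleavage under the basic coupling conditions. C5 emerges as a methyl ether, so a late demethylation has to distinguish it from the C3 methoxyl on the other side of the same carbonyl.
- Comparison: this road is better at C3 and its ring closure is not in doubt. The chosen plan sets against it a purchased ring A whose C5 oxygen is distinct from the first step, no late demethylation and no hindered cross-coupling.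

**Alternative 2:** Ring A is built last, on a finished pyranone, by cutting C4a–C5 and tracing the rest of ring A to a four-membered ring. Forward, heating the racemic cyclobutenone A5 would open it to a dienylketene that electrocyclises onto the pyranone and tautomerises to the 5,8-quinol A4 (Moore rearrangement). Methylation of the unchelated C8 hydroxyl and hydrogenolysis of the benzyl ether would finish.
- Merits: the substitution of ring A is dictated by the cyclobutenone and not by aromatic substitution rules; chelation differentiates the C5 and C8 hydroxyls, so selective C8 methylation is credible; the C3 methoxyl is present from the start.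
- Weak points: A5 requires the pyranone ring to be made first, metalated next to its ring oxygen, and added to one specific carbonyl of an unsymmetrical squaric acid derivative. A4 is a para-hydroquinone that air oxidises to the quinone. Many steps are spent constructing a ring that can be bought.
- Comparison: this road handles C3 and the C5/C8 distinction more elegantly. The chosen plan answers with fewer steps, air-stable sulfonate intermediates and a ring A that needs no construction.

**Alternative 3:** Ring C is cut at C4–C4a and O1–C2 into the phenol A7 and the racemic β-ketoester A8. Heating the two neat, or with P2O5 (Simonis conditions), would give the flavone A6 directly. Cleavage of the C5 methyl ether and of the mesylate would follow.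
- Merits: the shortest assembly, one step to the whole skeleton with the C3 methoxyl in place; A7 has a single free ortho position, so the carbon that becomes C4a is not in question.
- Weak points: the uncatalysed condensation needs temperatures above 200 °C; the α-methoxy group slows both transesterification and C-acylation; the Pechmann mode would give an isomeric 4-aryl-3-methoxycoumarin that is hard to separate. An aryl mesylate must also survive these conditions, and A7 is not a commodity chemical. C5 again arrives methylated and must be freed next to the C3 methoxyl.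
- Comparison: if the condensation were clean, this road would be shorter than the chosen plan. The chosen plan offers a ring closure between −78 °C and room temperature whose regiochemistry is fixed by structure, and a C5 oxygen that never has to be demethylated.

Key step: step 7

Remark on the chemistry: carbinol 9 is formed as a racemate and its stereocentre is removed in step 6; neither the compounds of the key step nor the target contain a stereocentre.

## Route

**Step 1**
Reactants: 1 3,4,5-trimethoxyphenol
Product: 2 6-hydroxy-2,3,4-trimethoxybenzaldehyde
Conditions: MgCl2, Et3N, (CH2O)n, MeCN, reflux; aq. HCl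
Reagents that add atoms: paraformaldehyde (as formaldehyde), C=O
Why: Magnesium-phenoxide-directed ortho-formylation (Casnati–Skattebøl reaction): the chelated phenoxide attacks formaldehyde at the ortho carbon and a second formaldehyde oxidises the benzylic alkoxide to the aldehyde. The two ortho positions of 1 are equivalent, so only one salicylaldehyde can form.

**Step 2**
Reactants: 2 6-hydroxy-2,3,4-trimethoxybenzaldehyde; 3 4-methylbenzenesulfonyl chloride
Product: 4 2-formyl-3,4,5-trimethoxyphenyl 4-methylbenzenesulfonate
Conditions: TsCl, Et3N, DMAP (cat.), CH2Cl2, 0 °C to rt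
Reagents that add atoms: none
Why: DMAP-catalysed O-sulfonylation of the only hydroxyl. The tosylate makes this oxygen non-nucleophilic for step 7 and lowers the electron density of ring A.

**Step 3**
Reactants: 5 5-hydroxy-2-methoxybenzaldehyde; 3 4-methylbenzenesulfonyl chloride
Product: 6 3-formyl-4-methoxyphenyl 4-methylbenzenesulfonate
Conditions: TsCl, Et3N, DMAP (cat.), CH2Cl2, 0 °C to rt
Reagents that add atoms: none
Why: O-sulfonylation of an unhindered phenol. The tosylate protects the C5' oxygen and deactivates the hydroquinone-type ring B toward oxidation and iodination.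

**Step 4**
Reactants: 6 3-formyl-4-methoxyphenyl 4-methylbenzenesulfonate
Product: 7 3-ethynyl-4-methoxyphenyl 4-methylbenzenesulfonate
Conditions: dimethyl (1-diazo-2-oxopropyl)phosphonate, K2CO3, MeOH, 0 °C to rt
Reagents that add atoms: dimethyl (1-diazo-2-oxopropyl)phosphonate, COP(=O)(OC)C(=[N+]=[N-])C(C)=O
Why: Ohira–Bestmann variant of the Seyferth–Gilbert homologation: the diazomethylphosphonate anion formed in methanol adds to the aldehyde, and loss of dimethyl phosphate and N2 with a 1,2-hydrogen shift gives the terminal alkyne. Aryl sulfonates are stable to carbonate in methanol at room temperature, conditions under which aryl acetates are removed in their presence.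

**Step 5**
Reactants: 7 3-ethynyl-4-methoxyphenyl 4-methylbenzenesulfonate; 4 2-formyl-3,4,5-trimethoxyphenyl 4-methylbenzenesulfonate
Product: 9 rac-2-{1-hydroxy-3-[2-methoxy-5-(tosyloxy)phenyl]prop-2-yn-1-yl}-3,4,5-trimethoxyphenyl 4-methylbenzenesulfonate, via alkynylmagnesium chloride 8 (not isolated)
Conditions: 7, iPrMgCl·LiCl, THF, 0 °C; then 4, −20 to 0 °C; aq. NH4Cl
Reagents that add atoms: isopropylmagnesium chloride–lithium chloride (iPrMgCl·LiCl), CC(C)[Mg]Cl.[Li+].[Cl-] (Mg and Cl stay only in 8; none in 9)
Why: Deprotonation of the terminal alkyne by the Grignard reagent and 1,2-addition of the alkynylmagnesium species to the aldehyde. An alkynylmagnesium halide is too weak a nucleophile to attack aryl sulfonates at this temperature. The carbinol centre is formed without control (racemic) and is removed in step 6.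

**Step 6**
Reactants: 9 rac-2-{1-hydroxy-3-[2-methoxy-5-(tosyloxy)phenyl]prop-2-yn-1-yl}-3,4,5-trimethoxyphenyl 4-methylbenzenesulfonate
Product: 10 1-[2,3,4-trimethoxy-6-(tosyloxy)phenyl]-3-[2-methoxy-5-(tosyloxy)phenyl]prop-2-yn-1-one
Conditions: MnO2 (activated, excess), CH2Cl2, rt
Reagents that add atoms: none
Why: MnO2 oxidation of a secondary alcohol that is both benzylic and propargylic. The neutral heterogeneous conditions leave sulfonates, methyl ethers and the alkyne untouched.

**Step 7**
Reactants: 10 1-[2,3,4-trimethoxy-6-(tosyloxy)phenyl]-3-[2-methoxy-5-(tosyloxy)phenyl]prop-2-yn-1-one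
Product: 11 3-iodo-7,8-dimethoxy-2-[2-methoxy-5-(tosyloxy)phenyl]-4-oxo-4H-chromen-5-yl 4-methylbenzenesulfonate
Conditions: ICl (1.2 equiv), CH2Cl2, −78 °C to rt; aq. Na2S2O3
Reagents that add atoms: iodine monochloride, ClI
Why: ICl transfers an iodine cation to the alkyne of 10, and the resulting iodonium ion is polarised toward the carbon bearing ring B, which is remote from the carbonyl and stabilised by the ortho-methoxyaryl group; the oxygen of the ring A methoxyl ortho to the ketone opens it anti at that carbon, forming O1–C2 and C3–I, and chloride then removes the methyl group from the aryl methyl oxonium ion as chloromethane. The closest known reaction type is the ICl-induced demethylative cyclisation of 2-methoxyaryl alkynyl ketones to 3-iodochromones. Ring C closes in the 6-endo-dig mode with oxygen as nucleophile, and no stereocentre is formed. The 5-exo closure to an aurone skeleton would need attack at the alkyne carbon next to the carbonyl, the end of the iodonium ion with the least positive charge. The choice of ortho oxygen is secured because the other one is a sulfonate ester and not nucleophilic, which fixes the 5-oxy-7,8-dimethoxy pattern; the reacting methoxyl is flanked on both sides and twisted out of conjugation, which raises its nucleophilicity. The ring B methoxyl could only close a benzofuran by 5-endo attack at the same electron-poor carbon next to the carbonyl, so it should not compete. Iodination of the arenes must also be avoided: both tosyloxy groups lower the electron density of rings A and B, and low temperature with near-stoichiometric ICl reserves the reagent for the alkyne.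

**Step 8**
Reactants: 11 3-iodo-7,8-dimethoxy-2-[2-methoxy-5-(tosyloxy)phenyl]-4-oxo-4H-chromen-5-yl 4-methylbenzenesulfonate
Product: 13 5-hydroxy-2-(5-hydroxy-2-methoxyphenyl)-3,7,8-trimethoxy-4H-chromen-4-one, via 3-iodo diphenol 12 (not isolated)
Conditions: NaOMe (excess), MeOH–DMF, 60 °C; then CuI (20 mol %), 110 °C; aq. HCl
Reagents that add atoms: sodium methoxide, C[O-].[Na+]
Why: Methoxide first cleaves the aryl sulfonates at sulfur, the C5 one fastest because its phenoxide is conjugated with the C4 carbonyl; the resulting bis-phenoxide of 12 has an electron-rich ring C that resists methoxide addition at C2, and any C5' sulfonate left is cleaved during the hot stage. CuI then mediates an Ullmann-type C–O coupling of the C3 iodide with methoxide, a reaction type established for aryl and vinyl iodides, halogenated flavones included. Acidification returns both phenols.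

## Compound list

1 | 3,4,5-trimethoxyphenol | COc1cc(O)cc(OC)c1OC | starting material
2 | 6-hydroxy-2,3,4-trimethoxybenzaldehyde | O=Cc1c(O)cc(OC)c(OC)c1OC | intermediate
3 | 4-methylbenzenesulfonyl chloride | Cc1ccc(S(=O)(=O)Cl)cc1 | starting material
4 | 2-formyl-3,4,5-trimethoxyphenyl 4-methylbenzenesulfonate | O=Cc1c(OS(=O)(=O)c2ccc(C)cc2)cc(OC)c(OC)c1OC | intermediate
5 | 5-hydroxy-2-methoxybenzaldehyde | COc1ccc(O)cc1C=O | starting material
6 | 3-formyl-4-methoxyphenyl 4-methylbenzenesulfonate | COc1ccc(OS(=O)(=O)c2ccc(C)cc2)cc1C=O | intermediate
7 | 3-ethynyl-4-methoxyphenyl 4-methylbenzenesulfonate | COc1ccc(OS(=O)(=O)c2ccc(C)cc2)cc1C#C | intermediate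
8 | {[2-methoxy-5-(tosyloxy)phenyl]ethynyl}magnesium chloride (formed in the flask, not isolated) | COc1ccc(OS(=O)(=O)c2ccc(C)cc2)cc1C#C[Mg]Cl | intermediate
9 | rac-2-{1-hydroxy-3-[2-methoxy-5-(tosyloxy)phenyl]prop-2-yn-1-yl}-3,4,5-trimethoxyphenyl 4-methylbenzenesulfonate (racemic carbinol) | COc1ccc(OS(=O)(=O)c2ccc(C)cc2)cc1C#CC(O)c1c(OC)c(OC)c(OC)cc1OS(=O)(=O)c1ccc(C)cc1 | intermediate
10 | 1-[2,3,4-trimethoxy-6-(tosyloxy)phenyl]-3-[2-methoxy-5-(tosyloxy)phenyl]prop-2-yn-1-one | COc1ccc(OS(=O)(=O)c2ccc(C)cc2)cc1C#CC(=O)c1c(OC)c(OC)c(OC)cc1OS(=O)(=O)c1ccc(C)cc1 | intermediate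
11 | 3-iodo-7,8-dimethoxy-2-[2-methoxy-5-(tosyloxy)phenyl]-4-oxo-4H-chromen-5-yl 4-methylbenzenesulfonate | COc1ccc(OS(=O)(=O)c2ccc(C)cc2)cc1-c1oc2c(OC)c(OC)cc(OS(=O)(=O)c3ccc(C)cc3)c2c(=O)c1I | intermediate
12 | 5-hydroxy-2-(5-hydroxy-2-methoxyphenyl)-3-iodo-7,8-dimethoxy-4H-chromen-4-one (present as its disodium salt, not isolated) | COc1ccc(O)cc1-c1oc2c(OC)c(OC)cc(O)c2c(=O)c1I | intermediate
13 | 5-hydroxy-2-(5-hydroxy-2-methoxyphenyl)-3,7,8-trimethoxy-4H-chromen-4-one (5,5'-dihydroxy-3,7,8,2'-tetramethoxyflavone) | COc1ccc(O)cc1-c1oc2c(OC)c(OC)cc(O)c2c(=O)c1OC | target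

## Step count and risk

Total: 8 steps. Longest linear sequence: 6 steps (steps 1, 2, 5, 6, 7, 8 from 1; equally steps 3, 4, 5, 6, 7, 8 from 5).

**Step 7 (key step).** The most likely failures are electrophilic iodination of ring A at its one free position (between the tosyloxy and methoxy groups), and simple anti addition of ICl across the triple bond without ring closure. The second could happen because the doubly ortho-substituted aryl ketone is twisted and the methoxyl may engage slowly. Fallback, from 10, closing the ring and placing the iodine in separate operations: BCl3 (CH2Cl2, −78 to 0 °C) should cleave, under chelation control, only the methyl ether ortho to the ketone, giving 1-[2-hydroxy-3,4-dimethoxy-6-(tosyloxy)phenyl]-3-[2-methoxy-5-(tosyloxy)phenyl]prop-2-yn-1-one F1. Catalytic TfOH should then close it by 6-endo oxa-Michael addition to 7,8-dimethoxy-2-[2-methoxy-5-(tosyloxy)phenyl]-4-oxo-4H-chromen-5-yl 4-methylbenzenesulfonate F2. Iodination at C3 with I2 and (NH4)2Ce(NO3)6 in MeCN returns to the route at 11.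

**Step 8.** Three processes threaten this step: methoxide addition at C2 with opening or contraction of ring C; reductive loss of the iodine under the copper/methoxide conditions; and O-methylation of the C5' phenoxide by methyl tosylate released during sulfonate cleavage. Fallback, from 11, keeping both tosylates so that only the new C3 hydroxyl can be methylated:
- halogen–magnesium exchange (iPrMgCl·LiCl, THF, −40 °C) to the C3 magnesium species 3-(chloromagnesio)-7,8-dimethoxy-2-[2-methoxy-5-(tosyloxy)phenyl]-4-oxo-4H-chromen-5-yl 4-methylbenzenesulfonate F3;
- trapping with B(OMe)3 to the dimethyl boronate, dimethyl {7,8-dimethoxy-2-[2-methoxy-5-(tosyloxy)phenyl]-4-oxo-5-(tosyloxy)-4H-chromen-3-yl}boronate F4;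
- oxidation in the same flask (H2O2, AcOH) to 3-hydroxy-7,8-dimethoxy-2-[2-methoxy-5-(tosyloxy)phenyl]-4-oxo-4H-chromen-5-yl 4-methylbenzenesulfonate F5;
- methylation (MeI, K2CO3, acetone) to 3,7,8-trimethoxy-2-[2-methoxy-5-(tosyloxy)phenyl]-4-oxo-4H-chromen-5-yl 4-methylbenzenesulfonate F6;
- cleavage of both sulfonates (KOH, MeOH–H2O, reflux), which returns to the route at 13.

**Step 5.** Addition to the doubly ortho-substituted, electron-rich aldehyde may be slow. During that time the sulfonyl group could migrate from the phenolic oxygen to the neighbouring magnesium alkoxide, freeing the ortho phenoxide, which would later close ring C through the wrong oxygen. Fallback, from 4, avoiding any alkoxide next to the sulfonate: Pinnick oxidation (NaClO2, NaH2PO4, 2-methyl-2-butene, t-BuOH–H2O) to 2,3,4-trimethoxy-6-(tosyloxy)benzoic acid F7, then oxalyl chloride with catalytic DMF to 2,3,4-trimethoxy-6-(tosyloxy)benzoyl chloride F8. Acyl Sonogashira coupling of F8 with 7 (PdCl2(PPh3)2, CuI, Et3N, THF, rt) returns to the route at 10, bypassing 9 and step 6.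

**Step 4.** Homologation of the electron-rich aldehyde is slow, and partial methanolysis of the aryl sulfonate by carbonate in methanol could compete. Fallback, from 5, reversing the order of events: Ohira–Bestmann homologation of the free phenol (extra K2CO3) to 3-ethynyl-4-methoxyphenol F9, then tosylation with 3 (Et3N, DMAP, CH2Cl2), which returns to the route at 7.

## Further compounds

F1 | step 7 | 1-[2-hydroxy-3,4-dimethoxy-6-(tosyloxy)phenyl]-3-[2-methoxy-5-(tosyloxy)phenyl]prop-2-yn-1-one | COc1ccc(OS(=O)(=O)c2ccc(C)cc2)cc1C#CC(=O)c1c(O)c(OC)c(OC)cc1OS(=O)(=O)c1ccc(C)cc1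
F2 | step 7 | 7,8-dimethoxy-2-[2-methoxy-5-(tosyloxy)phenyl]-4-oxo-4H-chromen-5-yl 4-methylbenzenesulfonate | COc1ccc(OS(=O)(=O)c2ccc(C)cc2)cc1-c1cc(=O)c2c(OS(=O)(=O)c3ccc(C)cc3)cc(OC)c(OC)c2o1
F3 | step 8 | 3-(chloromagnesio)-7,8-dimethoxy-2-[2-methoxy-5-(tosyloxy)phenyl]-4-oxo-4H-chromen-5-yl 4-methylbenzenesulfonate | COc1ccc(OS(=O)(=O)c2ccc(C)cc2)cc1-c1oc2c(OC)c(OC)cc(OS(=O)(=O)c3ccc(C)cc3)c2c(=O)c1[Mg]Cl
F4 | step 8 | dimethyl {7,8-dimethoxy-2-[2-methoxy-5-(tosyloxy)phenyl]-4-oxo-5-(tosyloxy)-4H-chromen-3-yl}boronate | COc1ccc(OS(=O)(=O)c2ccc(C)cc2)cc1-c1oc2c(OC)c(OC)cc(OS(=O)(=O)c3ccc(C)cc3)c2c(=O)c1B(OC)OC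
F5 | step 8 | 3-hydroxy-7,8-dimethoxy-2-[2-methoxy-5-(tosyloxy)phenyl]-4-oxo-4H-chromen-5-yl 4-methylbenzenesulfonate | COc1ccc(OS(=O)(=O)c2ccc(C)cc2)cc1-c1oc2c(OC)c(OC)cc(OS(=O)(=O)c3ccc(C)cc3)c2c(=O)c1O
F6 | step 8 | 3,7,8-trimethoxy-2-[2-methoxy-5-(tosyloxy)phenyl]-4-oxo-4H-chromen-5-yl 4-methylbenzenesulfonate | COc1ccc(OS(=O)(=O)c2ccc(C)cc2)cc1-c1oc2c(OC)c(OC)cc(OS(=O)(=O)c3ccc(C)cc3)c2c(=O)c1OC
F7 | step 5 | 2,3,4-trimethoxy-6-(tosyloxy)benzoic acid | O=C(O)c1c(OS(=O)(=O)c2ccc(C)cc2)cc(OC)c(OC)c1OC
F8 | step 5 | 2,3,4-trimethoxy-6-(tosyloxy)benzoyl chloride | O=C(Cl)c1c(OS(=O)(=O)c2ccc(C)cc2)cc(OC)c(OC)c1OC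
F9 | step 4 | 3-ethynyl-4-methoxyphenol | COc1ccc(O)cc1C#C
A1 | alternative 1 | 1-[5-(benzyloxy)-2-methoxyphenyl]-2-methoxy-3-[2-(methoxymethoxy)-3,4,6-trimethoxyphenyl]propane-1,3-dione | COCOc1c(C(=O)C(OC)C(=O)c2cc(OCc3ccccc3)ccc2OC)c(OC)cc(OC)c1OC
A2 | alternative 1 | 1-iodo-3,4,6-trimethoxy-2-(methoxymethoxy)benzene | COCOc1c(I)c(OC)cc(OC)c1OC
A3 | alternative 1 | 1-[5-(benzyloxy)-2-methoxyphenyl]-2-methoxyethan-1-one | COCC(=O)c1cc(OCc2ccccc2)ccc1OC
A4 | alternative 2 | 2-[5-(benzyloxy)-2-methoxyphenyl]-5,8-dihydroxy-3,7-dimethoxy-4H-chromen-4-one | COc1ccc(OCc2ccccc2)cc1-c1oc2c(O)c(OC)cc(O)c2c(=O)c1OC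
A5 | alternative 2 | rac-4-{6-[5-(benzyloxy)-2-methoxyphenyl]-5-methoxy-4-oxo-4H-pyran-2-yl}-4-hydroxy-3-methoxycyclobut-2-en-1-one | COC1=CC(=O)C1(O)c1cc(=O)c(OC)c(-c2cc(OCc3ccccc3)ccc2OC)o1
A6 | alternative 3 | 3,5,7,8-tetramethoxy-2-[2-methoxy-5-(methanesulfonyloxy)phenyl]-4H-chromen-4-one | COc1ccc(OS(C)(=O)=O)cc1-c1oc2c(OC)c(OC)cc(OC)c2c(=O)c1OC
A7 | alternative 3 | 2,3,5-trimethoxyphenol | COc1cc(O)c(OC)c(OC)c1
A8 | alternative 3 | rac-ethyl 2-methoxy-3-[2-methoxy-5-(methanesulfonyloxy)phenyl]-3-oxopropanoate | CCOC(=O)C(OC)C(=O)c1cc(OS(C)(=O)=O)ccc1OC
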